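## Structural features

Positions are numbered in the order of the atoms in the SMILES string of the target (C1 is the methyl on C2, N36 the lactam nitrogen); "beta" means the face of the angular methyl C32. Pyrrospirone O has a trans-anti-trans decahydrofluorene core: cyclohexane ring A (C2, C3, C4, C6, C31, C33), cyclopentane ring B (C6, C7, C30, C29, C31) and cyclohexane ring C (C22, C23, C25, C27, C29, C30), the last carrying a trisubstituted C25–C27 epoxide. The C7 oxygen O8 is an aryl ether to a para-phenylene whose benzylic C15 is bound to the hemiaminal C16 of a 3-acyl-5-hydroxypyrrolidin-2-one (C16, C18, C19, C34, N36); the enolised acyl carbon C20 sits on C22, so C7–O8–arene–C15–C16–C18–C19–C20–C22–C30 form a strained 13-membered paracyclophane. Eleven contiguous stereocentres line the carbocycle (C2, C4, C6, C7, C30, C22, C23, C25, C27, C29 and the quaternary C31, which lies between the methines C6 and C29), and C16 is a twelfth, epimerisable one. The fragile groups are the epoxide, the N-acyl hemiaminal (dehydration, ring–chain tautomerism), the enolised beta-keto amide and the bent arene. The real difficulty is the angular-methyl quaternary centre C31 inside two trans ring fusions, the equatorial methyls on C2 and C4 anti to that axial methyl, and the late closure of the cyclophane. The key step exploits the cyclohexene retron hidden in ring A: with a C2=C33 double bond in place, C6–C31 and C3–C4 can be made by a [4+2] addition, and the three atoms C29–C30–C7 that tether diene and dienophile become ring B.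

## Logic of the disconnections

45 to 44. The aryl C9–O8 bond is cut. This opens the paracyclophane while every stereocentre and the heterocycle stay in place, and a copper-mediated C–O coupling can close the ring through a metallacycle one atom larger than the product. The forward step must couple the hindered C7 alkoxide with retention, at high dilution, next to a hemiaminal and an enol; C16 is left to equilibrate.

44 to 37 and 42. C18–C19 and N36–C16 are cut. C20/C34 and C16 stand in a 1,4-dicarbonyl relation, the retron for alkylating a beta-keto amide with an alpha-chloro ketone, after which the primary amide adds to the new ketone by itself. Arene and heterocycle are thereby reduced to one small ketone. The demand is C-alkylation under mild base and no acid.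

42 to 41 to 38 and 39. The C16 ketone is traced to an alcohol and the aryl–C15 bond is cut. An aryl Grignard reagent opening an epoxide gives the three-carbon chain with chloride already in place. The demand is mono-metalation of a diiodide, so that one iodide survives for the last step.

37 to 36 to 34 and 35. The amide is traced to a nitrile and C19–C20 is cut. Acylation of a nitrile anion by the C20 ester adds C19 and C34 in one step. The demand is a hindered ester as acceptor and a neutral hydration that spares the epoxide.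

34 to 32. The two epoxide C–O bonds are cut. The halohydrin route is chosen because trans-diaxial opening on the rigid ring fixes the beta face. The demand is that ring C holds the only alkene at this stage.

32 to 31. C25=C27 is cut. Ring-closing metathesis closes ring C from two alkenes that are otherwise inert. The demand is a 1,1-disubstituted partner on C29.

31 to 28. C22–C23 is cut. An Ireland–Claisen rearrangement makes this bond, sets C22 and C23 together and places C20 as a carboxyl group. The demand is an (E)-ketene acetal and an enantiopure allylic ester.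

28 to 27 to 22 and 26. The C7–H bond and C30–C22 are cut. The C7 ketone serves twice: it activates C30 for alkylation and is then reduced to the beta alcohol. The demand is kinetic enolisation at C30 without epimerising C6.

26 to 24 and 25; 24 to 23. The ester C–O bond is cut and the alcohol is traced to its racemate, resolved by a lipase.

22 to 21 to 20 to 19. Functional groups are interchanged: the isopropenyl group comes from a tertiary alcohol, the ketone from the C7 alcohol, both from silyl ethers. The isopropenyl group is kept masked up to here because hydrogen-atom transfer reduces a 1,1-disubstituted alkene faster than the ring A alkene, and because the later halohydrin step needs a single alkene. The demand is a regioselective dehydration.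

19 to 18. The C2–H bond is cut. A radical hydrogenation is needed because the equatorial C1 methyl is the thermodynamic, not the sterically favoured, outcome.

18 to 16 to 15. The C5 methyl is traced to the ester that activated the dienophile.

15 to 14. C6–C31 and C3–C4 are cut (key step). Two rings, the quaternary centre and three stereocentres collapse to an open-chain trienoate with two tether stereocentres. The demand is endo selectivity and one diene face, with a diene terminus that is fully substituted.

14 to 12 and 13. C4=C6 is cut (Horner–Wadsworth–Emmons). The demand is no epimerisation of the alpha-silyloxy aldehyde.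

12 to 11 to 8 and 9. C33–C2 and C31–C32 are cut. Carbometalation of an alkyne followed by cross-coupling builds the trisubstituted (E)-diene with defined geometry, which ketone olefination would not. The primary silyl ether is oxidised directly.

8 to 7 to 6 to 5. C31≡C33 is traced to the lactone carbonyl by one-carbon homologation of the lactol.

5 to 2 and 3; 2 to 1. C27–C29 is cut (aldol with acetone). The chiral-pool lactone supplies C7 and steers C29 to the trans position.

## Other disconnections considered

Alternative 1: The cut is the aryl–C15 bond of the macrocycle. Zerovalent palladium from Pd(OAc)2 and triphenylphosphine would insert into the aryl iodide of the seco compound A1, add across its exocyclic 5-methylene group and eliminate to the 13-membered benzylidene lactam A2, which would still have to be hydrated to the hemiaminal.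
- In its favour: the ring closes through a larger palladacycle, the enamide polarisation sends the aryl group to the terminal carbon, and the hindered C7 ether could be made earlier, intermolecularly.
- Against it here: the acid needed for the hydration of A2 threatens the epoxide; a conjugated benzylidene adds strain to the bent arene; and the 3-acyl-5-methylene lactam of A1 can tautomerise into the ring or eliminate towards C18.
- Comparison: on structure it addresses only the cyclophane, so it competes with steps 27 and 28, not with step 9, and the eleven carbocyclic stereocentres would still need the chosen cycloaddition. On mechanism it is the better of the two ring closures, because carbopalladation does not depend on the hindered C7 alkoxide as the copper etherification does. On step economy it is about equal (lactam methylenation, arylation, Heck reaction, hydration against four steps).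

Alternative 2: The cut is C29–C30. Rh2(OAc)4 would decompose the diazo keto ester A3, and 1,5 insertion of the carbenoid into a C–H bond of the methylene on the quaternary carbon would close cyclopentanone ring B as the beta-keto ester A4.
- In its favour: the quaternary C31 and the ring A methyls would be settled on a simple cyclohexane beforehand, and the insertion runs neutral at room temperature.
- Against it here: the reacting methylene is deactivated by the beta-acyloxy group and competes with methyl and ring C–H bonds; C29 would be set only by discrimination of two diastereotopic hydrogens; ring A with its three stereocentres needs its own sequence; and C27/C28 must still be grown from the pivalate.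
- Comparison: on structure it forms one ring and one bond where step 9 forms two rings, two bonds and three stereocentres. On mechanism it is milder and avoids the hindered diene terminus. It is the better plan on one point: A4 already has the C7 ketone and an ester on C30, so ring C could be annulated without the desilylation, oxidation and regio-sensitive enolate alkylation of steps 13, 14 and 18. On step economy it is estimated longer overall.

Alternative 3: The cuts are C16–C18 and C19–C34. Base would deprotonate the aryl-tethered alpha-tosyl isocyanide of A5, Michael addition to the vinyl ketone would close the macrocycle, and attack of the enolate on the isocyanide carbon with loss of sulfinate would give the cyclophane pyrrole A6.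
- In its favour: two C–C bonds, the heterocycle and the macrocycle arise in one operation from a vinyl ketone that is easily made from the C20 ester. In bonds per step this is the equal of step 9.
- Against it here: a secondary isocyanide anion must close a strained 13-membered ring against oligomerisation. A6 is at the wrong oxidation level: C34 and C16 must be oxidised and the resulting C18=C19 bond reduced beside epoxide and arene. A planar pyrrole also adds strain, and C16 is set last.
- Comparison: on structure it, like alternative 1, answers the endgame and not the core. On mechanism it is an anionic stepwise annulation that needs a strong base where step 9 is pericyclic. On step economy the short assembly is offset by two or three redox corrections.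

Key step: step 9

Assumption: the 16S hemiaminal of 45 is taken to be the more stable epimer inside the macrocycle, so that ring–chain equilibration under the conditions of step 28 delivers it.

## Route

Step 1
Reactants: 1 (S)-5-(hydroxymethyl)dihydrofuran-2(3H)-one
Product: 2 (S)-5-[(triethylsilyloxy)methyl]dihydrofuran-2(3H)-one
Conditions: Et3SiCl, imidazole, CH2Cl2, 0 °C
Reagents that add atoms: chlorotriethylsilane CC[Si](Cl)(CC)CC
Why: Silylation of the primary alcohol; the triethylsilyl ether is chosen because it can later be oxidised directly to the aldehyde beside bulkier silyl ethers, and no stereocentre is touched.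

Step 2
Reactants: 2 (S)-5-[(triethylsilyloxy)methyl]dihydrofuran-2(3H)-one; 3 acetone
Product: 5 (3S,5S)-3-[2-(triethylsilyloxy)propan-2-yl]-5-[(triethylsilyloxy)methyl]dihydrofuran-2(3H)-one, via lithium aldolate 4 (not isolated)
Conditions: LiN(i-Pr)2, THF, −78 °C; acetone; then Et3SiOTf, −78 → −20 °C
Reagents that add atoms: triethylsilyl trifluoromethanesulfonate CC[Si](CC)(CC)OS(=O)(=O)C(F)(F)F
Why: Aldol addition of the lactone enolate to acetone from the face anti to the C7 side chain gives the 3,5-trans lactone and sets C29; silylating the aldolate in the flask prevents retro-aldol cleavage. The tertiary silyl ether is the masked isopropenyl group.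

Step 3
Reactants: 5 (3S,5S)-3-[2-(triethylsilyloxy)propan-2-yl]-5-[(triethylsilyloxy)methyl]dihydrofuran-2(3H)-one
Product: 6 (3S,5S)-3-[2-(triethylsilyloxy)propan-2-yl]-5-[(triethylsilyloxy)methyl]oxolan-2-ol (anomers)
Conditions: i-Bu2AlH, CH2Cl2, −78 °C
Reagents that add atoms: none
Why: Partial reduction of a lactone stops at the lactol because the tetrahedral aluminium alkoxide is stable at low temperature; silyl ethers are inert.

Step 4
Reactants: 6 (3S,5S)-3-[2-(triethylsilyloxy)propan-2-yl]-5-[(triethylsilyloxy)methyl]oxolan-2-ol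
Product: 7 (2S,4R)-1-(triethylsilyloxy)-4-[2-(triethylsilyloxy)propan-2-yl]hex-5-yn-2-ol
Conditions: dimethyl (1-diazo-2-oxopropyl)phosphonate, K2CO3, MeOH, 0 °C → rt
Reagents that add atoms: dimethyl (1-diazo-2-oxopropyl)phosphonate CC(=O)C(=[N+]=[N-])P(=O)(OC)OC
Why: Seyferth–Gilbert homologation in the Ohira–Bestmann variant acts on the open hydroxy aldehyde form of the lactol and adds C33 as the alkyne terminus; the mild carbonate base should leave C29 and the silyl ethers intact.

Step 5
Reactants: 7 (2S,4R)-1-(triethylsilyloxy)-4-[2-(triethylsilyloxy)propan-2-yl]hex-5-yn-2-ol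
Product: 8 (2S,4R)-2-(tert-butyldimethylsilyloxy)-1-(triethylsilyloxy)-4-[2-(triethylsilyloxy)propan-2-yl]hex-5-yne
Conditions: t-BuMe2SiOTf, 2,6-lutidine, CH2Cl2, −78 °C
Reagents that add atoms: tert-butyldimethylsilyl trifluoromethanesulfonate CC(C)(C)[Si](C)(C)OS(=O)(=O)C(F)(F)F
Why: Silylation of the secondary alcohol with the silyl triflate distinguishes the C7 oxygen from the primary triethylsilyl ether.

Step 6
Reactants: 8 (2S,4R)-2-(tert-butyldimethylsilyloxy)-1-(triethylsilyloxy)-4-[2-(triethylsilyloxy)propan-2-yl]hex-5-yne; 9 2-bromopropene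
Product: 11 (2S,4R,5E)-2-(tert-butyldimethylsilyloxy)-5,7-dimethyl-1-(triethylsilyloxy)-4-[2-(triethylsilyloxy)propan-2-yl]octa-5,7-diene, via alkenylalane 10 (not isolated)
Conditions: Me3Al, Cp2ZrCl2 (0.2 equiv), CH2Cl2, 0 °C → rt; then 2-bromopropene, Pd(PPh3)4 (5 mol%), THF, rt
Reagents that add atoms: trimethylaluminium C[Al](C)C
Why: Zirconium-catalysed syn-carboalumination (Negishi) puts the methyl C32 on C31 and aluminium on C33 on the same side, which fixes the E geometry. Palladium-catalysed cross-coupling of the alkenylalane with 2-bromopropene then forms C33–C2 with retention and completes the 2,4-dimethyl diene.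

Step 7
Reactants: 11 (2S,4R,5E)-2-(tert-butyldimethylsilyloxy)-5,7-dimethyl-1-(triethylsilyloxy)-4-[2-(triethylsilyloxy)propan-2-yl]octa-5,7-diene
Product: 12 (2S,4R,5E)-2-(tert-butyldimethylsilyloxy)-5,7-dimethyl-4-[2-(triethylsilyloxy)propan-2-yl]octa-5,7-dienal
Conditions: (COCl)2, DMSO, CH2Cl2, −78 → −40 °C; Et3N, −78 → 0 °C
Reagents that add atoms: none
Why: Under Swern conditions a primary triethylsilyl ether is converted directly into the aldehyde, while the secondary tert-butyldimethylsilyl and the tertiary triethylsilyl ether do not react. The alpha-silyloxy aldehyde is used at once to avoid epimerisation at C7.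

Step 8
Reactants: 12 (2S,4R,5E)-2-(tert-butyldimethylsilyloxy)-5,7-dimethyl-4-[2-(triethylsilyloxy)propan-2-yl]octa-5,7-dienal; 13 trimethyl phosphonoacetate
Product: 14 methyl (2E,4S,6R,7E)-4-(tert-butyldimethylsilyloxy)-7,9-dimethyl-6-[2-(triethylsilyloxy)propan-2-yl]deca-2,7,9-trienoate
Conditions: LiCl, DBU, MeCN, 0 °C → rt
Reagents that add atoms: none
Why: Horner–Wadsworth–Emmons reaction under the mild LiCl/amine conditions gives the (E)-enoate and should not epimerise the alpha-silyloxy aldehyde.

Step 9
Reactants: 14 methyl (2E,4S,6R,7E)-4-(tert-butyldimethylsilyloxy)-7,9-dimethyl-6-[2-(triethylsilyloxy)propan-2-yl]deca-2,7,9-trienoate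
Product: 15 methyl (1R,3S,3aR,4S,7aR)-3-(tert-butyldimethylsilyloxy)-6,7a-dimethyl-1-[2-(triethylsilyloxy)propan-2-yl]-2,3,3a,4,5,7a-hexahydro-1H-indene-4-carboxylate
Conditions: Me2AlCl (2 equiv), CH2Cl2, −78 → 0 °C, 0.01 M
Reagents that add atoms: none
Why: Me2AlCl binds the ester carbonyl and lowers the dienophile LUMO, so that the concerted, asynchronous, suprafacial [4+2] addition of the C4=C6 enoate across the C31=C33–C2=C3 diene can run far below the temperature at which the Z-disposed methyl C32 would enter 1,5-hydrogen shifts. The closest known reaction type is the Lewis-acid-promoted intramolecular Diels–Alder reaction of terminally activated (E)-nona-2,7,9-trienoates to trans-fused hydrindenes. Ring A closes as a cyclohexene by the new sigma bonds C6–C31 and C4–C3; ring B closes as a cyclopentane in the fused mode, because the three-atom tether C29–C30–C7 joins the diene terminus C31 to the dienophile carbon C6. C4 follows from the E geometry of the enoate (ester trans to C7); C6 and the quaternary C31 follow from the endo-ester transition state, which puts H6 and the methyl C32 on opposite faces (trans fusion), and aluminium complexation strengthens this endo preference. The absolute sense is relayed from C29: its bulky 2-silyloxyprop-2-yl group should take the quasi-equatorial site of the forming five-membered ring, which is the site cis to the methyl C32, while the C7 silyl ether, cis-1,3 to it, is carried along. The step therefore needs endo over exo selectivity and one diene face over the other; the first is secured by the (E)-enoate under Lewis-acid activation, the second by the C29 stereocentre, whose influence is enlarged on purpose by masking the isopropenyl group as a tertiary silyl ether. Me2AlCl also scavenges adventitious acid, which protects the diene and the silyl ethers.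

Step 10
Reactants: 15 methyl (1R,3S,3aR,4S,7aR)-3-(tert-butyldimethylsilyloxy)-6,7a-dimethyl-1-[2-(triethylsilyloxy)propan-2-yl]-2,3,3a,4,5,7a-hexahydro-1H-indene-4-carboxylate
Product: 16 [(1R,3S,3aR,4S,7aR)-3-(tert-butyldimethylsilyloxy)-6,7a-dimethyl-1-[2-(triethylsilyloxy)propan-2-yl]-2,3,3a,4,5,7a-hexahydro-1H-inden-4-yl]methanol
Conditions: i-Bu2AlH, CH2Cl2, −78 → 0 °C
Reagents that add atoms: none
Why: Hydride reduction of the ester to the primary alcohol; silyl ethers and the trisubstituted alkene are inert.

Step 11
Reactants: 16 [(1R,3S,3aR,4S,7aR)-3-(tert-butyldimethylsilyloxy)-6,7a-dimethyl-1-[2-(triethylsilyloxy)propan-2-yl]-2,3,3a,4,5,7a-hexahydro-1H-inden-4-yl]methanol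
Product: 18 (1R,3S,3aR,4S,7aR)-3-(tert-butyldimethylsilyloxy)-4,6,7a-trimethyl-1-[2-(triethylsilyloxy)propan-2-yl]-2,3,3a,4,5,7a-hexahydro-1H-indene, via mesylate 17 (not isolated)
Conditions: MsCl, Et3N, CH2Cl2, 0 °C; then LiEt3BH, THF, 0 °C → rt
Reagents that add atoms: none
Why: Sulfonylation and SN2 displacement by hydride turn CH2OH into the methyl C5; C4 is not affected.

Step 12
Reactants: 18 (1R,3S,3aR,4S,7aR)-3-(tert-butyldimethylsilyloxy)-4,6,7a-trimethyl-1-[2-(triethylsilyloxy)propan-2-yl]-2,3,3a,4,5,7a-hexahydro-1H-indene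
Product: 19 (1R,3S,3aR,4S,6R,7aR)-3-(tert-butyldimethylsilyloxy)-4,6,7a-trimethyl-1-[2-(triethylsilyloxy)propan-2-yl]octahydro-1H-indene
Conditions: Mn(dpm)3 (10 mol%), PhSiH3, t-BuOOH, i-PrOH, rt
Reagents that add atoms: none
Why: Metal-hydride hydrogen-atom transfer (Mukaiyama-type hydrogenation) adds H to C33 and leaves a tertiary radical at C2, which should take the second hydrogen on the face that leaves the methyl C1 equatorial, anti to the axial methyl C32; catalytic hydrogenation would add from the open alpha face and give the axial methyl. The ring A alkene is the only alkene in 18, which is why the isopropenyl group is still masked.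

Step 13
Reactants: 19 (1R,3S,3aR,4S,6R,7aR)-3-(tert-butyldimethylsilyloxy)-4,6,7a-trimethyl-1-[2-(triethylsilyloxy)propan-2-yl]octahydro-1H-indene
Product: 20 (1R,3S,3aR,4S,6R,7aR)-1-(2-hydroxypropan-2-yl)-4,6,7a-trimethyloctahydro-1H-inden-3-ol
Conditions: Bu4NF, THF, 50 °C
Reagents that add atoms: none
Why: Fluoride cleaves both silyl ethers; warming is needed for the hindered tertiary one.

Step 14
Reactants: 20 (1R,3S,3aR,4S,6R,7aR)-1-(2-hydroxypropan-2-yl)-4,6,7a-trimethyloctahydro-1H-inden-3-ol
Product: 21 (1R,3aR,4S,6R,7aS)-1-(2-hydroxypropan-2-yl)-4,6,7a-trimethyloctahydro-1H-inden-3-one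
Conditions: Dess–Martin periodinane, NaHCO3, CH2Cl2, rt
Reagents that add atoms: none
Why: Only the secondary alcohol can be oxidised, and the non-basic conditions should not epimerise C6 next to the new ketone.

Step 15
Reactants: 21 (1R,3aR,4S,6R,7aS)-1-(2-hydroxypropan-2-yl)-4,6,7a-trimethyloctahydro-1H-inden-3-one
Product: 22 (1S,3aR,4S,6R,7aS)-4,6,7a-trimethyl-1-(prop-1-en-2-yl)octahydro-1H-inden-3-one
Conditions: SOCl2, pyridine, CH2Cl2, −30 → 0 °C
Reagents that add atoms: none
Why: Dehydration through the chlorosulfite with pyridine as base; a methyl hydrogen is removed, because the only alternative, H29, is hindered and would give a tetrasubstituted exocyclic alkene strained against the methyl C32, so the isopropenyl group is expected.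

Step 16
Reactants: 23 (E)-pent-3-en-2-ol (racemic)
Product: 24 (2S,3E)-pent-3-en-2-ol
Conditions: Novozym 435 (immobilised lipase), vinyl acetate, MTBE, rt, run past half conversion
Reagents that add atoms: none
Why: Lipase-catalysed kinetic resolution: the enzyme acetylates the (R)-enantiomer of methyl carbinols, so the (S)-alcohol remains and is separated from the acetate.

Step 17
Reactants: 24 (2S,3E)-pent-3-en-2-ol; 25 bromoacetyl bromide
Product: 26 (2S,3E)-pent-3-en-2-yl bromoacetate
Conditions: pyridine, CH2Cl2, 0 °C
Reagents that add atoms: none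
Why: Acylation of the alcohol by the acid bromide; the stereocentre is not involved.

Step 18
Reactants: 22 (1S,3aR,4S,6R,7aS)-4,6,7a-trimethyl-1-(prop-1-en-2-yl)octahydro-1H-inden-3-one; 26 (2S,3E)-pent-3-en-2-yl bromoacetate
Product: 27 (2S,3E)-pent-3-en-2-yl 2-[(1S,2R,3aR,4S,6R,7aS)-4,6,7a-trimethyl-3-oxo-1-(prop-1-en-2-yl)octahydro-1H-inden-2-yl]acetate
Conditions: LiN(i-Pr)2, THF, −78 °C; then 26, DMPU, −78 → −40 °C
Reagents that add atoms: none
Why: Kinetic deprotonation takes place at the methylene C30 and not at the hindered methine C6; the bromoacetate is attacked from the face anti to the adjacent isopropenyl group and to the methyl C32, which sets C30 trans to C29. Low temperature and a reactive electrophile limit proton exchange.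

Step 19
Reactants: 27 (2S,3E)-pent-3-en-2-yl 2-[(1S,2R,3aR,4S,6R,7aS)-4,6,7a-trimethyl-3-oxo-1-(prop-1-en-2-yl)octahydro-1H-inden-2-yl]acetate
Product: 28 (2S,3E)-pent-3-en-2-yl 2-[(1S,2R,3S,3aR,4S,6R,7aS)-3-hydroxy-4,6,7a-trimethyl-1-(prop-1-en-2-yl)octahydro-1H-inden-2-yl]acetate
Conditions: NaBH4, MeOH, −20 °C
Reagents that add atoms: none
Why: A small hydride should attack the cyclopentanone from the alpha face, anti to the axial methyl C32, giving the alcohol trans to the C30 substituent; this is the 7S configuration needed for an etherification with retention. The ester is not reduced at this temperature.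

Step 20
Reactants: 28 (2S,3E)-pent-3-en-2-yl 2-[(1S,2R,3S,3aR,4S,6R,7aS)-3-hydroxy-4,6,7a-trimethyl-1-(prop-1-en-2-yl)octahydro-1H-inden-2-yl]acetate
Product: 31 methyl (2S,3R,4E)-2-[(1S,2S,3S,3aR,4S,6R,7aS)-3-hydroxy-4,6,7a-trimethyl-1-(prop-1-en-2-yl)octahydro-1H-inden-2-yl]-3-methylhex-4-enoate, via silyl ketene acetal 29 (not isolated), via carboxylic acid 30 (not isolated)
Conditions: LiN(i-Pr)2 (2.5 equiv), Me3SiCl, THF, −78 °C → rt → 50 °C; 1 M HCl; then Me3SiCHN2, MeOH/toluene, rt
Reagents that add atoms: (trimethylsilyl)diazomethane C[Si](C)(C)C=[N+]=[N-]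
Why: Ireland–Claisen rearrangement: LiN(i-Pr)2 in THF gives the (E)-silyl ketene acetal, and the chair transition state with the carbinol methyl equatorial transfers the chirality of the (S)-allylic ester to C23 and sets C22 anti to it. The C7 alkoxide is silylated in the flask and freed on acidic work-up, and the acid is esterified with Me3SiCHN2. C22 also remains epimerisable, and its equatorial configuration is the stable one.

Step 21
Reactants: 31 methyl (2S,3R,4E)-2-[(1S,2S,3S,3aR,4S,6R,7aS)-3-hydroxy-4,6,7a-trimethyl-1-(prop-1-en-2-yl)octahydro-1H-inden-2-yl]-3-methylhex-4-enoate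
Product: 32 methyl 9-hydroxy-1,3,4a,5,7-pentamethyl-2,3,4,4a,4b,7,8,8a,9,9a-decahydro-1H-fluorene-8-carboxylate (C25=C27 alkene; stereocentres as in 45)
Conditions: second-generation Grubbs catalyst RuCl2(=CHPh)(PCy3)(H2IMes) (5 mol%), CH2Cl2, 40 °C
Reagents that add atoms: none
Why: Ring-closing metathesis between the isopropenyl and the propenyl group closes ring C as a trisubstituted cyclohexene and releases propene; no other alkene is present.

Step 22
Reactants: 32 methyl 9-hydroxy-1,3,4a,5,7-pentamethyl-2,3,4,4a,4b,7,8,8a,9,9a-decahydro-1H-fluorene-8-carboxylate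
Product: 34 methyl 5,6-epoxy-9-hydroxy-1,3,4a,5,7-pentamethyldodecahydro-1H-fluorene-8-carboxylate (beta C25–C27 epoxide), via bromohydrin 33 (not isolated)
Conditions: NBS, THF/H2O, 0 °C; then K2CO3, MeOH, rt
Reagents that add atoms: water O
Why: Reversible bromonium formation and trans-diaxial (Fürst–Plattner) opening by water at the tertiary C27 put OH on the beta face at C27 and Br on the alpha face at C25; base then closes the beta epoxide by SN2 at C25. Markovnikov and diaxial preferences agree only for this isomer.

Step 23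
Reactants: 34 methyl 5,6-epoxy-9-hydroxy-1,3,4a,5,7-pentamethyldodecahydro-1H-fluorene-8-carboxylate; 35 acetonitrile
Product: 36 3-(5,6-epoxy-9-hydroxy-1,3,4a,5,7-pentamethyldodecahydro-1H-fluoren-8-yl)-3-oxopropanenitrile
Conditions: n-BuLi, MeCN, THF, −78 °C; then 34, −78 → −40 °C
Reagents that add atoms: none
Why: Claisen-type acylation of (cyanomethyl)lithium by the ester; excess reagent deprotonates the C7 hydroxyl and the product, which protects C22 from epimerisation, and the hindered epoxide should not be attacked at low temperature.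

Step 24
Reactants: 36 3-(5,6-epoxy-9-hydroxy-1,3,4a,5,7-pentamethyldodecahydro-1H-fluoren-8-yl)-3-oxopropanenitrile
Product: 37 3-(5,6-epoxy-9-hydroxy-1,3,4a,5,7-pentamethyldodecahydro-1H-fluoren-8-yl)-3-oxopropanamide
Conditions: [PtH(PMe2OH)(PMe2O)2H] (5 mol%), EtOH/H2O, 80 °C
Reagents that add atoms: water O
Why: Platinum-catalysed hydration of the nitrile under neutral conditions gives the primary amide without touching the epoxide.

Step 25
Reactants: 38 1,4-diiodobenzene; 39 epichlorohydrin (racemic)
Product: 41 1-chloro-3-(4-iodophenyl)propan-2-ol (racemic), via aryl Grignard reagent 40 (not isolated)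
Conditions: i-PrMgCl·LiCl, THF, −20 °C; then CuI (10 mol%), epichlorohydrin, −20 → 0 °C
Reagents that add atoms: none
Why: Iodine–magnesium exchange on one C–I bond, then copper-catalysed opening of the epoxide at its terminal carbon forms the aryl–C15 bond; the second iodide is kept for the final coupling.

Step 26
Reactants: 41 1-chloro-3-(4-iodophenyl)propan-2-ol
Product: 42 1-chloro-3-(4-iodophenyl)propan-2-one
Conditions: Dess–Martin periodinane, CH2Cl2, rt
Reagents that add atoms: none
Why: Oxidation of the secondary alcohol to the ketone; the stereocentre of 41 disappears, so the racemate is sufficient.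

Step 27
Reactants: 37 3-(5,6-epoxy-9-hydroxy-1,3,4a,5,7-pentamethyldodecahydro-1H-fluoren-8-yl)-3-oxopropanamide; 42 1-chloro-3-(4-iodophenyl)propan-2-one
Product: 44 3-acyl-5-hydroxy-5-(4-iodobenzyl)pyrrolidin-2-one in its enol form (acyl = C20 carbonyl of the epoxy hydroxy tricycle; C16 epimers), via open-chain keto amide 43 (not isolated)
Conditions: K2CO3, NaI (cat.), acetone, 0 °C → rt
Reagents that add atoms: none
Why: C-alkylation of the beta-keto amide enolate by the alpha-chloro ketone (iodide catalysis) forms C18–C19; the primary amide nitrogen then adds to the new C16 ketone and gives the five-membered hemiaminal. C16 and C19 are equilibrating positions.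

Step 28
Reactants: 44 3-acyl-5-hydroxy-5-(4-iodobenzyl)pyrrolidin-2-one (seco compound)
Product: 45 Pyrrospirone O
Conditions: CuI, 3,4,7,8-tetramethyl-1,10-phenanthroline, Cs2CO3, toluene, 100 °C, 1 mM
Reagents that add atoms: none
Why: Ullmann-type coupling: the caesium C7 alkoxide binds monovalent copper, and oxidative addition of the aryl iodide followed by reductive elimination from trivalent copper forms O8–C9 with retention at C7, the ring closing through a 14-membered metallacycle at high dilution. C16 can equilibrate by ring–chain tautomerism to the natural hemiaminal.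

## Compound list

1 | (S)-5-(hydroxymethyl)dihydrofuran-2(3H)-one | OC[C@@H]1CCC(=O)O1 | starting material
2 | (S)-5-[(triethylsilyloxy)methyl]dihydrofuran-2(3H)-one | CC[Si](CC)(CC)OC[C@@H]1CCC(=O)O1 | intermediate
3 | acetone | CC(C)=O | starting material
4 | lithium 2-[(3S,5S)-2-oxo-5-[(triethylsilyloxy)methyl]oxolan-3-yl]propan-2-olate | CC[Si](CC)(CC)OC[C@@H]1C[C@@H](C(C)(C)[O-])C(=O)O1.[Li+] | intermediate
5 | (3S,5S)-3-[2-(triethylsilyloxy)propan-2-yl]-5-[(triethylsilyloxy)methyl]dihydrofuran-2(3H)-one | CC[Si](CC)(CC)OC[C@@H]1C[C@@H](C(C)(C)O[Si](CC)(CC)CC)C(=O)O1 | intermediate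
6 | (3S,5S)-3-[2-(triethylsilyloxy)propan-2-yl]-5-[(triethylsilyloxy)methyl]oxolan-2-ol (anomers) | CC[Si](CC)(CC)OC[C@@H]1C[C@@H](C(C)(C)O[Si](CC)(CC)CC)C(O)O1 | intermediate
7 | (2S,4R)-1-(triethylsilyloxy)-4-[2-(triethylsilyloxy)propan-2-yl]hex-5-yn-2-ol | CC[Si](CC)(CC)OC[C@@H](O)C[C@@H](C(C)(C)O[Si](CC)(CC)CC)C#C | intermediate
8 | (2S,4R)-2-(tert-butyldimethylsilyloxy)-1-(triethylsilyloxy)-4-[2-(triethylsilyloxy)propan-2-yl]hex-5-yne | CC[Si](CC)(CC)OC[C@@H](O[Si](C)(C)C(C)(C)C)C[C@@H](C(C)(C)O[Si](CC)(CC)CC)C#C | intermediate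
9 | 2-bromopropene | CC(Br)=C | starting material
10 | (E)-alkenyldimethylalane from syn-carboalumination of 8 (methyl on C31, AlMe2 on C33) | CC[Si](CC)(CC)OC[C@@H](O[Si](C)(C)C(C)(C)C)C[C@@H](C(C)(C)O[Si](CC)(CC)CC)/C(C)=C/[Al](C)C | intermediate
11 | (2S,4R,5E)-2-(tert-butyldimethylsilyloxy)-5,7-dimethyl-1-(triethylsilyloxy)-4-[2-(triethylsilyloxy)propan-2-yl]octa-5,7-diene | CC[Si](CC)(CC)OC[C@@H](O[Si](C)(C)C(C)(C)C)C[C@@H](C(C)(C)O[Si](CC)(CC)CC)/C(C)=C/C(C)=C | intermediate
12 | (2S,4R,5E)-2-(tert-butyldimethylsilyloxy)-5,7-dimethyl-4-[2-(triethylsilyloxy)propan-2-yl]octa-5,7-dienal | O=C[C@@H](O[Si](C)(C)C(C)(C)C)C[C@@H](C(C)(C)O[Si](CC)(CC)CC)/C(C)=C/C(C)=C | intermediate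
13 | trimethyl phosphonoacetate | COC(=O)CP(=O)(OC)OC | starting material
14 | methyl (2E,4S,6R,7E)-4-(tert-butyldimethylsilyloxy)-7,9-dimethyl-6-[2-(triethylsilyloxy)propan-2-yl]deca-2,7,9-trienoate | COC(=O)/C=C/[C@@H](O[Si](C)(C)C(C)(C)C)C[C@@H](C(C)(C)O[Si](CC)(CC)CC)/C(C)=C/C(C)=C | intermediate
15 | methyl (1R,3S,3aR,4S,7aR)-3-(tert-butyldimethylsilyloxy)-6,7a-dimethyl-1-[2-(triethylsilyloxy)propan-2-yl]-2,3,3a,4,5,7a-hexahydro-1H-indene-4-carboxylate | COC(=O)[C@H]1CC(C)=C[C@@]2(C)[C@H](C(C)(C)O[Si](CC)(CC)CC)C[C@H](O[Si](C)(C)C(C)(C)C)[C@H]12 | intermediate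
16 | [(1R,3S,3aR,4S,7aR)-3-(tert-butyldimethylsilyloxy)-6,7a-dimethyl-1-[2-(triethylsilyloxy)propan-2-yl]-2,3,3a,4,5,7a-hexahydro-1H-inden-4-yl]methanol | OC[C@H]1CC(C)=C[C@@]2(C)[C@H](C(C)(C)O[Si](CC)(CC)CC)C[C@H](O[Si](C)(C)C(C)(C)C)[C@H]12 | intermediate
17 | methanesulfonate of 16 | CS(=O)(=O)OC[C@H]1CC(C)=C[C@@]2(C)[C@H](C(C)(C)O[Si](CC)(CC)CC)C[C@H](O[Si](C)(C)C(C)(C)C)[C@H]12 | intermediate
18 | (1R,3S,3aR,4S,7aR)-3-(tert-butyldimethylsilyloxy)-4,6,7a-trimethyl-1-[2-(triethylsilyloxy)propan-2-yl]-2,3,3a,4,5,7a-hexahydro-1H-indene | C[C@H]1CC(C)=C[C@@]2(C)[C@H](C(C)(C)O[Si](CC)(CC)CC)C[C@H](O[Si](C)(C)C(C)(C)C)[C@H]12 | intermediate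
19 | (1R,3S,3aR,4S,6R,7aR)-3-(tert-butyldimethylsilyloxy)-4,6,7a-trimethyl-1-[2-(triethylsilyloxy)propan-2-yl]octahydro-1H-indene | C[C@H]1C[C@@H](C)C[C@@]2(C)[C@H](C(C)(C)O[Si](CC)(CC)CC)C[C@H](O[Si](C)(C)C(C)(C)C)[C@H]12 | intermediate
20 | (1R,3S,3aR,4S,6R,7aR)-1-(2-hydroxypropan-2-yl)-4,6,7a-trimethyloctahydro-1H-inden-3-ol | C[C@H]1C[C@@H](C)C[C@@]2(C)[C@H](C(C)(C)O)C[C@H](O)[C@H]12 | intermediate
21 | (1R,3aR,4S,6R,7aS)-1-(2-hydroxypropan-2-yl)-4,6,7a-trimethyloctahydro-1H-inden-3-one | C[C@H]1C[C@@H](C)C[C@@]2(C)[C@H](C(C)(C)O)CC(=O)[C@H]12 | intermediate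
22 | (1S,3aR,4S,6R,7aS)-4,6,7a-trimethyl-1-(prop-1-en-2-yl)octahydro-1H-inden-3-one | C[C@H]1C[C@@H](C)C[C@@]2(C)[C@H](C(C)=C)CC(=O)[C@H]12 | intermediate
23 | (E)-pent-3-en-2-ol (racemic) | CC(O)/C=C/C | starting material
24 | (2S,3E)-pent-3-en-2-ol | C[C@H](O)/C=C/C | intermediate
25 | bromoacetyl bromide | BrCC(Br)=O | starting material
26 | (2S,3E)-pent-3-en-2-yl bromoacetate | BrCC(=O)O[C@@H](C)/C=C/C | intermediate
27 | (2S,3E)-pent-3-en-2-yl 2-[(1S,2R,3aR,4S,6R,7aS)-4,6,7a-trimethyl-3-oxo-1-(prop-1-en-2-yl)octahydro-1H-inden-2-yl]acetate | C[C@H]1C[C@@H](C)C[C@@]2(C)[C@H](C(C)=C)[C@@H](CC(=O)O[C@@H](C)/C=C/C)C(=O)[C@H]12 | intermediate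
28 | (2S,3E)-pent-3-en-2-yl 2-[(1S,2R,3S,3aR,4S,6R,7aS)-3-hydroxy-4,6,7a-trimethyl-1-(prop-1-en-2-yl)octahydro-1H-inden-2-yl]acetate | C[C@H]1C[C@@H](C)C[C@@]2(C)[C@H](C(C)=C)[C@@H](CC(=O)O[C@@H](C)/C=C/C)[C@H](O)[C@H]12 | intermediate
29 | (E)-O-trimethylsilyl ketene acetal of 28 with the C7 hydroxyl as trimethylsilyl ether | C[C@H]1C[C@@H](C)C[C@@]2(C)[C@H](C(C)=C)[C@@H](/C=C(/O[Si](C)(C)C)O[C@@H](C)/C=C/C)[C@H](O[Si](C)(C)C)[C@H]12 | intermediate
30 | (2S,3R,4E)-2-[(1S,2S,3S,3aR,4S,6R,7aS)-3-hydroxy-4,6,7a-trimethyl-1-(prop-1-en-2-yl)octahydro-1H-inden-2-yl]-3-methylhex-4-enoic acid | C[C@H]1C[C@@H](C)C[C@@]2(C)[C@H](C(C)=C)[C@@H]([C@@H](C(=O)O)[C@H](C)/C=C/C)[C@H](O)[C@H]12 | intermediate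
31 | methyl (2S,3R,4E)-2-[(1S,2S,3S,3aR,4S,6R,7aS)-3-hydroxy-4,6,7a-trimethyl-1-(prop-1-en-2-yl)octahydro-1H-inden-2-yl]-3-methylhex-4-enoate | C[C@H]1C[C@@H](C)C[C@@]2(C)[C@H](C(C)=C)[C@@H]([C@@H](C(=O)OC)[C@H](C)/C=C/C)[C@H](O)[C@H]12 | intermediate
32 | methyl 9-hydroxy-1,3,4a,5,7-pentamethyl-2,3,4,4a,4b,7,8,8a,9,9a-decahydro-1H-fluorene-8-carboxylate (rings A, B, C; C25=C27 alkene; stereocentres as in 45) | C[C@H]1C[C@@H](C)C[C@@]2(C)[C@H]3[C@@H]([C@@H](C(=O)OC)[C@H](C)C=C3C)[C@H](O)[C@H]12 | intermediate
33 | methyl 6-bromo-5,9-dihydroxy-1,3,4a,5,7-pentamethyldodecahydro-1H-fluorene-8-carboxylate (C25 alpha-Br, C27 beta-OH) | C[C@H]1C[C@@H](C)C[C@@]2(C)[C@H]3[C@@H]([C@@H](C(=O)OC)[C@H](C)[C@H](Br)[C@@]3(C)O)[C@H](O)[C@H]12 | intermediate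
34 | methyl 5,6-epoxy-9-hydroxy-1,3,4a,5,7-pentamethyldodecahydro-1H-fluorene-8-carboxylate (beta C25–C27 epoxide) | C[C@H]1C[C@@H](C)C[C@@]2(C)[C@H]3[C@@H]([C@@H](C(=O)OC)[C@H](C)[C@H]4O[C@@]34C)[C@H](O)[C@H]12 | intermediate
35 | acetonitrile | CC#N | starting material
36 | 3-(5,6-epoxy-9-hydroxy-1,3,4a,5,7-pentamethyldodecahydro-1H-fluoren-8-yl)-3-oxopropanenitrile | C[C@H]1C[C@@H](C)C[C@@]2(C)[C@H]3[C@@H]([C@@H](C(=O)CC#N)[C@H](C)[C@H]4O[C@@]34C)[C@H](O)[C@H]12 | intermediate
37 | 3-(5,6-epoxy-9-hydroxy-1,3,4a,5,7-pentamethyldodecahydro-1H-fluoren-8-yl)-3-oxopropanamide | C[C@H]1C[C@@H](C)C[C@@]2(C)[C@H]3[C@@H]([C@@H](C(=O)CC(N)=O)[C@H](C)[C@H]4O[C@@]34C)[C@H](O)[C@H]12 | intermediate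
38 | 1,4-diiodobenzene | Ic1ccc(I)cc1 | starting material
39 | epichlorohydrin (racemic) | ClCC1CO1 | starting material
40 | 4-iodophenylmagnesium chloride | Cl[Mg]c1ccc(I)cc1 | intermediate
41 | 1-chloro-3-(4-iodophenyl)propan-2-ol (racemic) | OC(CCl)Cc1ccc(I)cc1 | intermediate
42 | 1-chloro-3-(4-iodophenyl)propan-2-one | O=C(CCl)Cc1ccc(I)cc1 | intermediate
43 | 2-[3-(4-iodophenyl)-2-oxopropyl]-3-oxo-3-(5,6-epoxy-9-hydroxy-1,3,4a,5,7-pentamethyldodecahydro-1H-fluoren-8-yl)propanamide (C19 epimers) | C[C@H]1C[C@@H](C)C[C@@]2(C)[C@H]3[C@@H]([C@@H](C(=O)C(CC(=O)Cc5ccc(I)cc5)C(N)=O)[C@H](C)[C@H]4O[C@@]34C)[C@H](O)[C@H]12 | intermediate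
44 | 3-acyl-5-hydroxy-5-(4-iodobenzyl)pyrrolidin-2-one, enol form, acyl on C22 of the epoxy hydroxy tricycle (C16 epimers) | C[C@H]1C[C@@H](C)C[C@@]2(C)[C@H]3[C@@H]([C@@H](/C(O)=C5/C(=O)NC(O)(Cc6ccc(I)cc6)C5)[C@H](C)[C@H]4O[C@@]34C)[C@H](O)[C@H]12 | intermediate
45 | Pyrrospirone O | C[C@@H]1C[C@H](C)[C@H]2[C@H]3Oc4ccc(cc4)C[C@]4(O)C/C(=C(/O)[C@H]5[C@H](C)[C@H]6O[C@@]6(C)[C@H]([C@H]35)[C@]2(C)C1)C(=O)N4 | target

## Step count and least certain steps

Total step count: 28 steps. Longest linear sequence: 24 steps (steps 1–15, 18–24, 27 and 28, from 1).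

Step 9 (key step). The most likely failure is poor discrimination between the two diene faces, because the C7 silyl ether would prefer the other quasi-equatorial arrangement and so opposes C29. A second risk is ionisation or oligomerisation of the electron-rich diene by the Lewis acid before the fully substituted terminus C31 can bond. The fallback replaces substrate control by catalyst control. From 12, Wittig olefination with (triphenylphosphoranylidene)acetaldehyde would give the (2E)-trienal F1. Iminium activation by a chiral 5-benzyl-2-tert-butyl-3-methylimidazolidin-4-one salt (enantiomer matched to the required face), an organocatalytic intramolecular Diels–Alder reaction, should give the bicyclic aldehyde F2. NaBH4 reduction returns to the route at 16.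

Step 12. The most likely failure is hydrogen delivery to the C2 radical from the open alpha face, steric approach winning over product stability, which would leave the methyl C1 axial. The fallback puts C2 under thermodynamic control through a ketone. From 18, hydroboration–oxidation (BH3·THF; H2O2, NaOH) gives the C33 alcohol F3, with C2 still epimeric. Dess–Martin oxidation and NaOMe equilibration give the C33 ketone F4 with the methyl equatorial. Its tosylhydrazone F5 is reduced with catecholborane and NaOAc (Caglioti-type deoxygenation), which rejoins the route at 19.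

Step 18. The most likely failure is proton transfer between product and enolate, which would epimerise C6 towards the more stable cis-hydrindanone and allow a second alkylation. The fallback goes through an azaenolate. From 22, the N,N-dimethylhydrazone F6 is deprotonated at C30 with LiN(i-Pr)2 and alkylated with 26 to the hydrazone ester F7, since azaenolates do not equilibrate. Buffered aqueous CuCl2 hydrolysis returns 27.

Step 22. The most likely failure is formation of the bromonium ion on the beta face, which would place the epoxide on the alpha face after ring closure. The fallback is direct oxygen transfer from a peracid (mCPBA, NaHCO3, CH2Cl2): it attacks the face that the halogen electrophile prefers and so gives the complementary epoxide, leading from 32 to 34 without new intermediates.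

Step 28. The most likely failure is that the hindered C7 alkoxide does not reach the aryl–copper centre in the strained geometry, so that intermolecular coupling, protodeiodination or base-induced dehydration of the hemiaminal take over. The fallback reverses the order of bond formation and closes the ring by C–C alkylation; it sets out from 34 (with 41) and comes back at 45.
- From 41, silylation with t-BuPh2SiCl gives the silyl ether F8, and oxidation (mCPBA, TsOH, then 1,3,5-trimethoxybenzene) gives the aryl(2,4,6-trimethoxyphenyl)iodonium tosylate F9.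
- The sodium alkoxide of 34 (NaH, toluene) is O-arylated by F9 at room temperature, without metal and with retention, to the aryl ether ester F10.
- (Cyanomethyl)lithium gives the beta-keto nitrile F11, and platinum-catalysed hydration gives the beta-keto amide F12.
- Bu4NF buffered with AcOH frees the chlorohydrin F13, and Dess–Martin oxidation gives the alpha-chloro ketone F14.
- Intramolecular C-alkylation of F14 (Cs2CO3, NaI, MeCN, high dilution) and spontaneous hemiaminal formation give 45.

## Further compounds

F1 | step 9 | (2E,4S,6R,7E)-4-(tert-butyldimethylsilyloxy)-7,9-dimethyl-6-[2-(triethylsilyloxy)propan-2-yl]deca-2,7,9-trienal | O=C/C=C/[C@@H](O[Si](C)(C)C(C)(C)C)C[C@@H](C(C)(C)O[Si](CC)(CC)CC)/C(C)=C/C(C)=C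
F2 | step 9 | (1R,3S,3aR,4S,7aR)-3-(tert-butyldimethylsilyloxy)-6,7a-dimethyl-1-[2-(triethylsilyloxy)propan-2-yl]-2,3,3a,4,5,7a-hexahydro-1H-indene-4-carbaldehyde | O=C[C@H]1CC(C)=C[C@@]2(C)[C@H](C(C)(C)O[Si](CC)(CC)CC)C[C@H](O[Si](C)(C)C(C)(C)C)[C@H]12
F3 | step 12 | C33 alcohol from hydroboration of 18 (C33 alpha-OH, methyl C1 axial) | C[C@H]1C[C@H](C)[C@@H](O)[C@@]2(C)[C@H](C(C)(C)O[Si](CC)(CC)CC)C[C@H](O[Si](C)(C)C(C)(C)C)[C@H]12
F4 | step 12 | C33 ketone with equatorial methyl C1 | C[C@H]1C[C@@H](C)C(=O)[C@@]2(C)[C@H](C(C)(C)O[Si](CC)(CC)CC)C[C@H](O[Si](C)(C)C(C)(C)C)[C@H]12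
F5 | step 12 | tosylhydrazone of F4 | C[C@H]1C[C@@H](C)C(=NNS(=O)(=O)c3ccc(C)cc3)[C@@]2(C)[C@H](C(C)(C)O[Si](CC)(CC)CC)C[C@H](O[Si](C)(C)C(C)(C)C)[C@H]12
F6 | step 18 | N,N-dimethylhydrazone of 22 | C[C@H]1C[C@@H](C)C[C@@]2(C)[C@H](C(C)=C)CC(=NN(C)C)[C@H]12
F7 | step 18 | N,N-dimethylhydrazone of 27 | C[C@H]1C[C@@H](C)C[C@@]2(C)[C@H](C(C)=C)[C@@H](CC(=O)O[C@@H](C)/C=C/C)C(=NN(C)C)[C@H]12
F0 | step 22 | none | none
F8 | step 28 | tert-butyl{[1-chloro-3-(4-iodophenyl)propan-2-yl]oxy}diphenylsilane | CC(C)(C)[Si](OC(CCl)Cc1ccc(I)cc1)(c1ccccc1)c1ccccc1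
F9 | step 28 | {4-[2-(tert-butyldiphenylsilyloxy)-3-chloropropyl]phenyl}(2,4,6-trimethoxyphenyl)iodonium 4-methylbenzenesulfonate | COc1cc(OC)c([I+]c2ccc(CC(CCl)O[Si](c3ccccc3)(c3ccccc3)C(C)(C)C)cc2)c(OC)c1.Cc1ccc(cc1)S(=O)(=O)[O-]
F10 | step 28 | C7 aryl ether of 34 with the silyl-protected chlorohydrin side chain | C[C@H]1C[C@@H](C)C[C@@]2(C)[C@H]3[C@@H]([C@@H](C(=O)OC)[C@H](C)[C@H]4O[C@@]34C)[C@H](Oc5ccc(CC(CCl)O[Si](c6ccccc6)(c6ccccc6)C(C)(C)C)cc5)[C@H]12
F11 | step 28 | beta-keto nitrile from F10 | C[C@H]1C[C@@H](C)C[C@@]2(C)[C@H]3[C@@H]([C@@H](C(=O)CC#N)[C@H](C)[C@H]4O[C@@]34C)[C@H](Oc5ccc(CC(CCl)O[Si](c6ccccc6)(c6ccccc6)C(C)(C)C)cc5)[C@H]12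
F12 | step 28 | beta-keto amide from F11 | C[C@H]1C[C@@H](C)C[C@@]2(C)[C@H]3[C@@H]([C@@H](C(=O)CC(N)=O)[C@H](C)[C@H]4O[C@@]34C)[C@H](Oc5ccc(CC(CCl)O[Si](c6ccccc6)(c6ccccc6)C(C)(C)C)cc5)[C@H]12
F13 | step 28 | chlorohydrin from F12 | C[C@H]1C[C@@H](C)C[C@@]2(C)[C@H]3[C@@H]([C@@H](C(=O)CC(N)=O)[C@H](C)[C@H]4O[C@@]34C)[C@H](Oc5ccc(CC(O)CCl)cc5)[C@H]12
F14 | step 28 | alpha-chloro ketone from F13 | C[C@H]1C[C@@H](C)C[C@@]2(C)[C@H]3[C@@H]([C@@H](C(=O)CC(N)=O)[C@H](C)[C@H]4O[C@@]34C)[C@H](Oc5ccc(CC(=O)CCl)cc5)[C@H]12
A1 | alternative 1 | C7 4-iodophenyl ether carrying the 3-acyl-5-methylenepyrrolidin-2-one (seco compound) | C[C@H]1C[C@@H](C)C[C@@]2(C)[C@H]3[C@@H]([C@@H](/C(O)=C5/C(=O)NC(=C)C5)[C@H](C)[C@H]4O[C@@]34C)[C@H](Oc6ccc(I)cc6)[C@H]12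
A2 | alternative 1 | macrocyclic 5-benzylidene lactam (anhydro pyrrospirone O) | C[C@@H]1C[C@H](C)[C@H]2[C@H]3Oc4ccc(cc4)/C=C4\C/C(=C(/O)[C@H]5[C@H](C)[C@H]6O[C@@]6(C)[C@H]([C@H]35)[C@]2(C)C1)C(=O)N4
A3 | alternative 2 | diazo keto ester on the trimethylcyclohexane with the pivaloyloxyethyl chain | CC(C)(C)C(=O)OCC[C@]1(C)C[C@H](C)C[C@H](C)[C@H]1C(=O)C(=[N+]=[N-])C(=O)OC
A4 | alternative 2 | trans-hydrindanone beta-keto ester | CC(C)(C)C(=O)OC[C@H]([C@H]3C(=O)OC)[C@]2(C)C[C@H](C)C[C@H](C)[C@H]2C3=O
A5 | alternative 3 | C20 vinyl ketone with the aryl-tethered alpha-tosyl isocyanide on O8 | C[C@H]1C[C@@H](C)C[C@@]2(C)[C@H]3[C@@H]([C@@H](C(=O)C=C)[C@H](C)[C@H]4O[C@@]34C)[C@H](Oc5ccc(CC([N+]#[C-])S(=O)(=O)c6ccc(C)cc6)cc5)[C@H]12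
A6 | alternative 3 | macrocyclic 2-benzyl-4-acylpyrrole | C[C@@H]1C[C@H](C)[C@H]2[C@H]3Oc4ccc(cc4)Cc4cc(C(=O)[C@H]5[C@H](C)[C@H]6O[C@@]6(C)[C@H]([C@H]35)[C@]2(C)C1)c[nH]4
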